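Numbering used below (3,7-dioxabicyclo[3.3.0]octane): C1 carbinol, C2 and C6 aryl carbons, C5 bridgehead CH, C4 and C8 the CH2 groups; ring A = C1–C8–O7–C6–C5, ring B = C1–C2–O3–C4–C5. The SMILES is read as the (1S,2S,5R,6R) isomer, with both aryl groups endo (C2–aryl trans to C1–OH, C6–aryl trans to H5).
Retrosynthesis: both phenols become allyl ethers; C2–H is traced back to a C2 methyl ketal; ring B is cut at C1–C2 to a ring A ketone (C1=O) whose C5 side chain CH2–O–CH(OMe)Ar carries the future C2; ring A is cut at O7–C8 (diazoketone O–H insertion) and the chain at C5–C6 (aldol).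
Forward: an Evans syn-aldol joins C5–C6, O–H insertion closes ring A, DDQ turns the side-chain benzyl ether into a mixed acetal, light closes ring B, then silane reduction and deallylation.
Enabling feature: C1 is a carbonyl carbon inside ring A and the acetal C2–H is held five atoms away across C5–C4–O3. The excited C1=O oxygen can therefore take that hydrogen (1,6-transfer), and the 1,5-biradical can only close to the cis-fused ring B with the tertiary hydroxyl already on C1.
Stereochemistry: C5 and C6 come from the auxiliary-controlled syn-aldol (cis on ring A, C6 aryl endo); C1 comes from the tether (cis ring fusion); C2 comes from hydride delivery to the bicyclic oxocarbenium ion on its convex face (C2 aryl endo).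

Key step: step 9

Remark: Ar = 4-(allyloxy)-3-methoxyphenyl; 1, 3 and 6 are taken as commercial; 16 and 18 are carried as mixtures of epimers at the acetal (C2) carbon, which becomes planar in 19, so their SMILES leave that centre open.

Step 1
Reactants: 1 4-(allyloxy)-3-methoxybenzaldehyde
Product: 2 benzylic alcohol ArCH2OH
Conditions: NaBH4, MeOH, 0 °C
Reagents that add atoms: none
Why: Hydride reduction of an aromatic aldehyde with NaBH4 (carbonyl reduction) should give the benzylic alcohol cleanly, the aryl allyl ether being inert and no stereocentre being formed.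

Step 2
Reactants: 2 benzylic alcohol ArCH2OH; 3 methyl acrylate
Product: 5 ether acid ArCH2OCH2CH2CO2H, via methyl ester 4 (not isolated)
Conditions: KOtBu (10 mol%), THF, 0 °C to rt; then LiOH, H2O, rt; then 1 M HCl
Reagents that add atoms: lithium hydroxide [Li+].[OH-]
Why: Base-catalysed oxa-Michael addition of the benzylic alkoxide to the acrylate followed by saponification in the same flask should give the β-alkoxy acid, any transesterified material converging on the same acid, with no stereocentre formed.

Step 3
Reactants: 5 ether acid ArCH2OCH2CH2CO2H; 6 (R)-4-benzyloxazolidin-2-one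
Product: 8 imide (R)-4-benzyl-3-[3-(ArCH2O)propanoyl]oxazolidin-2-one, via pivalic mixed anhydride 7 (not isolated)
Conditions: PivCl, Et3N, THF, −20 °C; then 6, LiCl, −20 °C to rt
Reagents that add atoms: pivaloyl chloride CC(C)(C)C(=O)Cl (retained only in intermediate 7)
Why: N-Acylation of the oxazolidinone through a pivalic mixed anhydride with LiCl activation is the standard mild way to an Evans imide and should avoid β-elimination of the alkoxy group, the only stereocentre being that of the auxiliary.

Step 4
Reactants: 8 imide (R)-4-benzyl-3-[3-(ArCH2O)propanoyl]oxazolidin-2-one; 1 4-(allyloxy)-3-methoxybenzaldehyde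
Product: 10 syn-aldol adduct (R)-4-benzyl-3-[(2R,3R)-3-Ar-3-hydroxy-2-(ArCH2OCH2)propanoyl]oxazolidin-2-one, via dibutylboron Z-enolate 9 (not isolated)
Conditions: Bu2BOTf, iPr2NEt, CH2Cl2, −78 to 0 °C; then 1, −78 to 0 °C; then pH 7 buffer, MeOH, 30% H2O2, 0 °C
Reagents that add atoms: dibutylboron triflate CCCCB(CCCC)OS(=O)(=O)C(F)(F)F (retained only in intermediate 9)
Why: In this Evans syn-aldol reaction the Z-boron enolate should add to the aldehyde through a closed chair (Zimmerman–Traxler) transition state on the enolate face turned away from the benzyl group of the (R)-auxiliary, which sets the future C5 and C6 together as the (2R,3R) syn pair that becomes the cis relationship on ring A.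

Step 5
Reactants: 10 syn-aldol adduct (R)-4-benzyl-3-[(2R,3R)-3-Ar-3-hydroxy-2-(ArCH2OCH2)propanoyl]oxazolidin-2-one
Product: 12 hydroxy acid (2R,3R)-3-Ar-3-hydroxy-2-(ArCH2OCH2)propanoic acid, via peroxy acid 11 (not isolated)
Conditions: LiOH, 30% H2O2, THF/H2O, 0 °C; then Na2SO3; then 1 M HCl to pH 3
Reagents that add atoms: hydrogen peroxide OO
Why: Hydroperoxide cleavage of the imide (standard removal of the Evans auxiliary) attacks the exocyclic carbonyl group selectively at 0 °C and should leave the α-centre and the β-hydroxyl untouched while returning the auxiliary.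

Step 6
Reactants: 12 hydroxy acid (2R,3R)-3-Ar-3-hydroxy-2-(ArCH2OCH2)propanoic acid
Product: 14 diazoketone (3R,4R)-4-Ar-1-diazo-4-hydroxy-3-(ArCH2OCH2)butan-2-one, via isobutyl carbonic mixed anhydride 13 (not isolated)
Conditions: i-BuOCOCl, N-methylmorpholine, THF, −20 °C; then CH2N2, Et2O, −20 to 0 °C
Reagents that add atoms: isobutyl chloroformate CC(C)COC(=O)Cl (retained only in intermediate 13); diazomethane C=[N+]=[N-]
Why: Acylation of diazomethane by a mixed carbonic anhydride (the diazoketone stage of an Arndt–Eistert sequence) should give the α-diazoketone under non-acidic conditions in which the carboxylate is activated much faster than the hindered benzylic hydroxyl, without change at either stereocentre.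

Step 7
Reactants: 14 diazoketone (3R,4R)-4-Ar-1-diazo-4-hydroxy-3-(ArCH2OCH2)butan-2-one
Product: 15 ring A ketone (4R,5R)-5-Ar-4-(ArCH2OCH2)dihydrofuran-3(2H)-one
Conditions: Rh2(OAc)4 (1 mol%), CH2Cl2 (2 mM), rt
Reagents that add atoms: none
Why: Rh2(OAc)4-catalysed decomposition of the diazoketone and intramolecular O–H insertion of the derived carbenoid into the hydroxyl (five-membered oxonium ylide, then proton transfer) should close ring A as the tetrahydrofuran-3-one under neutral conditions, so that the epimerisable C5 centre and the cis relationship fixed by the aldol are kept.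

Step 8
Reactants: 15 ring A ketone (4R,5R)-5-Ar-4-(ArCH2OCH2)dihydrofuran-3(2H)-one
Product: 16 acetal ketone (4R,5R)-5-Ar-4-[ArCH(OMe)OCH2]dihydrofuran-3(2H)-one (both acetal epimers)
Conditions: DDQ (1.2 equiv), MeOH (5 equiv), NaHCO3, 4 Å molecular sieves, CH2Cl2, 0 °C
Reagents that add atoms: methanol CO
Why: DDQ should abstract hydride from the unhindered primary dialkoxybenzyl ether (the benzylic oxidation used to cleave p-methoxybenzyl ethers) to give an oxocarbenium ion that methanol traps as the mixed acetal, the cold buffered conditions sparing the hindered ring benzylic C6–H and the C5 centre, while the new acetal centre forms without control and is erased in step 10.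

Step 9
Reactants: 16 acetal ketone (4R,5R)-5-Ar-4-[ArCH(OMe)OCH2]dihydrofuran-3(2H)-one (both acetal epimers)
Product: 18 ketal alcohol (1S,5R,6R)-2,6-di-Ar-2-methoxy-3,7-dioxabicyclo[3.3.0]octan-1-ol (both C2 epimers), via 1,5-biradical 17 (not isolated)
Conditions: hν (medium-pressure Hg lamp, Pyrex, λ > 300 nm), degassed benzene (5 mM), rt
Reagents that add atoms: none
Why: Excitation of the ring A ketone (n,π*) should let the carbonyl oxygen abstract the acetal hydrogen of the side chain by 1,6-hydrogen transfer through a seven-membered transition state, and the resulting 1,5-biradical 17 (hydroxy-substituted C1 radical and dialkoxybenzyl C2 radical) should collapse by C1–C2 bond formation. The closest known reaction type is the Norrish–Yang photocyclisation of β-alkoxy ketones to tetrahydrofuran-3-ols, which is established for benzyl ethers of 4-(hydroxymethyl)tetrahydrofuran-3-ones and for acetal hydrogen donors. Ring B closes by intramolecular radical–radical combination of the 1,5-biradical, a five-membered ring closure that forms the bond between two fully substituted carbons without any ionic intermediate. The new C1 stereocentre is controlled by the C5–C4–O3 tether, because the side chain can reach C1 only from its own face of ring A, so the bicycle is cis-fused and the hydroxyl ends up cis to H5 (1S), while the C2 ketal centre forms as an epimer mixture that converges in step 10. The step needs site selectivity for the acetal C–H over α-cleavage and over other hydrogens, which the substrate secures because the side chain has no γ-hydrogen (that position is O3), the doubly oxygen-substituted benzylic C–H is the weakest in the molecule, and the ring hydrogens at C6 and C8 cannot reach the in-plane oxygen lone pair.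

Step 10
Reactants: 18 ketal alcohol (1S,5R,6R)-2,6-di-Ar-2-methoxy-3,7-dioxabicyclo[3.3.0]octan-1-ol (both C2 epimers)
Product: 20 bis(allyl ether) (1S,2S,5R,6R)-2,6-di-Ar-3,7-dioxabicyclo[3.3.0]octan-1-ol, via oxocarbenium ion 19 (not isolated)
Conditions: Et3SiH, BF3·OEt2, CH2Cl2, −78 to −40 °C; then NaHCO3 (aq)
Reagents that add atoms: none
Why: Ionic hydrogenation of the ketal (BF3-promoted loss of methoxide to the cyclic oxocarbenium ion 19, then hydride transfer from the silane) should deliver hydride to C2 on the convex face of the cis-fused bicycle, away from ring A and its endo C6 aryl group, so that both ketal epimers converge on the (2S) centre with the C2 aryl group endo.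

Step 11
Reactants: 20 bis(allyl ether) (1S,2S,5R,6R)-2,6-di-Ar-3,7-dioxabicyclo[3.3.0]octan-1-ol
Product: 21 target (1S,2S,5R,6R)-2,6-bis(4-hydroxy-3-methoxyphenyl)-3,7-dioxabicyclo[3.3.0]octan-1-ol
Conditions: Pd(PPh3)4 (5 mol%), K2CO3, MeOH, rt
Reagents that add atoms: none
Why: Pd(PPh3)4-catalysed transfer of the allyl groups to methoxide (Tsuji–Trost-type deallylation of aryl allyl ethers) should free both phenols under mild basic conditions that leave the acid-sensitive endo benzylic ethers and all four stereocentres untouched.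

Compound list
1 | 4-(allyloxy)-3-methoxybenzaldehyde | O=Cc1ccc(OCC=C)c(OC)c1 | starting material
2 | [4-(allyloxy)-3-methoxyphenyl]methanol | OCc1ccc(OCC=C)c(OC)c1 | intermediate
3 | methyl acrylate | C=CC(=O)OC | starting material
4 | methyl 3-{[4-(allyloxy)-3-methoxyphenyl]methoxy}propanoate | COC(=O)CCOCc1ccc(OCC=C)c(OC)c1 | intermediate
5 | 3-{[4-(allyloxy)-3-methoxyphenyl]methoxy}propanoic acid | OC(=O)CCOCc1ccc(OCC=C)c(OC)c1 | intermediate
6 | (R)-4-benzyloxazolidin-2-one | O=C1N[C@H](Cc2ccccc2)CO1 | starting material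
7 | 3-{[4-(allyloxy)-3-methoxyphenyl]methoxy}propanoic pivalic anhydride | CC(C)(C)C(=O)OC(=O)CCOCc1ccc(OCC=C)c(OC)c1 | intermediate
8 | (R)-4-benzyl-3-(3-{[4-(allyloxy)-3-methoxyphenyl]methoxy}propanoyl)oxazolidin-2-one | O=C(CCOCc1ccc(OCC=C)c(OC)c1)N1[C@H](Cc2ccccc2)COC1=O | intermediate
9 | (R)-4-benzyl-3-[(Z)-1-[(dibutylboranyl)oxy]-3-{[4-(allyloxy)-3-methoxyphenyl]methoxy}prop-1-en-1-yl]oxazolidin-2-one | CCCCB(CCCC)O/C(=C\COCc1ccc(OCC=C)c(OC)c1)N1[C@H](Cc2ccccc2)COC1=O | intermediate
10 | (R)-4-benzyl-3-[(2R,3R)-3-[4-(allyloxy)-3-methoxyphenyl]-2-({[4-(allyloxy)-3-methoxyphenyl]methoxy}methyl)-3-hydroxypropanoyl]oxazolidin-2-one | C=CCOc1ccc(cc1OC)[C@H](O)[C@@H](COCc1ccc(OCC=C)c(OC)c1)C(=O)N1[C@H](Cc2ccccc2)COC1=O | intermediate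
11 | (2R,3R)-3-[4-(allyloxy)-3-methoxyphenyl]-2-({[4-(allyloxy)-3-methoxyphenyl]methoxy}methyl)-3-hydroxypropaneperoxoic acid | C=CCOc1ccc(cc1OC)[C@H](O)[C@@H](COCc1ccc(OCC=C)c(OC)c1)C(=O)OO | intermediate
12 | (2R,3R)-3-[4-(allyloxy)-3-methoxyphenyl]-2-({[4-(allyloxy)-3-methoxyphenyl]methoxy}methyl)-3-hydroxypropanoic acid | C=CCOc1ccc(cc1OC)[C@H](O)[C@@H](COCc1ccc(OCC=C)c(OC)c1)C(=O)O | intermediate
13 | mixed anhydride of 12 with isobutyl hydrogen carbonate | C=CCOc1ccc(cc1OC)[C@H](O)[C@@H](COCc1ccc(OCC=C)c(OC)c1)C(=O)OC(=O)OCC(C)C | intermediate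
14 | (3R,4R)-4-[4-(allyloxy)-3-methoxyphenyl]-3-({[4-(allyloxy)-3-methoxyphenyl]methoxy}methyl)-1-diazo-4-hydroxybutan-2-one | C=CCOc1ccc(cc1OC)[C@H](O)[C@@H](COCc1ccc(OCC=C)c(OC)c1)C(=O)C=[N+]=[N-] | intermediate
15 | (4R,5R)-5-[4-(allyloxy)-3-methoxyphenyl]-4-({[4-(allyloxy)-3-methoxyphenyl]methoxy}methyl)dihydrofuran-3(2H)-one | C=CCOc1ccc(cc1OC)[C@@H]2OCC(=O)[C@@H]2COCc2ccc(OCC=C)c(OC)c2 | intermediate
16 | (4R,5R)-5-[4-(allyloxy)-3-methoxyphenyl]-4-({[4-(allyloxy)-3-methoxyphenyl](methoxy)methoxy}methyl)dihydrofuran-3(2H)-one, both epimers at the acetal carbon | C=CCOc1ccc(cc1OC)[C@@H]2OCC(=O)[C@@H]2COC(OC)c2ccc(OCC=C)c(OC)c2 | intermediate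
17 | 1,5-biradical from 16 (hydroxy-substituted C1 radical, dialkoxybenzyl C2 radical) | C=CCOc1ccc(cc1OC)[C@@H]2OC[C](O)[C@@H]2CO[C](OC)c2ccc(OCC=C)c(OC)c2 | intermediate
18 | (1S,5R,6R)-2,6-bis[4-(allyloxy)-3-methoxyphenyl]-2-methoxy-3,7-dioxabicyclo[3.3.0]octan-1-ol, both epimers at C2 | C=CCOc1ccc(cc1OC)[C@@H]2OC[C@@]3(O)[C@@H]2COC3(OC)c2ccc(OCC=C)c(OC)c2 | intermediate
19 | bicyclic oxocarbenium ion (C2=O3+) from 18 | C=CCOc1ccc(cc1OC)[C@@H]2OC[C@@]3(O)[C@@H]2C[O+]=C3c2ccc(OCC=C)c(OC)c2 | intermediate
20 | (1S,2S,5R,6R)-2,6-bis[4-(allyloxy)-3-methoxyphenyl]-3,7-dioxabicyclo[3.3.0]octan-1-ol | C=CCOc1ccc(cc1OC)[C@@H]2OC[C@@]3(O)[C@@H]2CO[C@H]3c2ccc(OCC=C)c(OC)c2 | intermediate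
21 | (1S,2S,5R,6R)-2,6-bis(4-hydroxy-3-methoxyphenyl)-3,7-dioxabicyclo[3.3.0]octan-1-ol | COc1cc([C@@H]2OC[C@@]3(O)[C@@H]2CO[C@H]3c2ccc(O)c(OC)c2)ccc1O | target

Total step count: 11. Longest linear sequence: 11 steps (1 to 21; aldehyde 1 enters again in step 4).

Steps most likely to fail

Step 9 (photocyclisation). The excited ketone may decay without hydrogen transfer (charge-transfer quenching by the dialkoxyaryl rings), or ring A may be lost by α-cleavage faster than the 1,6-hydrogen transfer. The fallback sets out from 15 and returns at 18; it replaces the photochemistry by a ground-state carbonyl coupling and also by-passes step 8. Oxidative debenzylation of 15 with DDQ in wet CH2Cl2 would give the hydroxy ketone (4R,5R)-5-Ar-4-(hydroxymethyl)dihydrofuran-3(2H)-one F1. Acylation with 4-(allyloxy)-3-methoxybenzoyl chloride and pyridine would give the keto ester F2. Intramolecular ketone–ester reductive coupling with low-valent titanium (TiCl3, Zn, DME, reflux; McMurry-type) would close ring B as the bicyclic enol ether (5R,6R)-2,6-di-Ar-3,7-dioxabicyclo[3.3.0]oct-1-ene F3. Epoxidation of the C1=C2 enol ether with dimethyldioxirane on the convex face, followed by opening with methanol at C2, would give 18.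

Step 7 (O–H insertion). The carbenoid may be captured by the side-chain ether oxygen (five-membered oxonium ylide, then 1,2-shift of the electron-rich benzyl group) or by the neighbouring aryl ring, in competition with the hydroxyl. The fallback sets out from 10 and returns at 15; it uses ionic etherification in place of carbenoid chemistry. Transamination of 10 with MeNH(OMe)·HCl and Me3Al would give the Weinreb amide F4, with auxiliary 6 recovered. Addition of chloromethyllithium (ICH2Cl, MeLi·LiBr, THF, −78 °C) would give the chloromethyl ketone F5. Ag2O-promoted intramolecular Williamson etherification (5-exo-tet displacement of chloride by the benzylic hydroxyl) would give 15.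

Step 10 (ionic hydrogenation). BF3 may ionise the electron-rich benzylic C6–O7 bond, with loss of the endo configuration at C6 or ring opening, before hydride transfer at C2 is complete. The fallback sets out from 18 and returns at 20; it uses carbonyl reduction and etherification at the primary carbon in place of oxocarbenium reduction. Mild hydrolysis of 18 (PPTS, aqueous acetone) would give the keto diol F6, in equilibrium with its cyclic hemiketal. Chelation-controlled reduction with Zn(BH4)2, in which hydride attacks the chelated α-hydroxy ketone from the side of the smaller C8 methylene, would give the triol F7 with the (S) benzylic carbinol. Selective tosylation of the primary hydroxyl (TsCl, Et3N, Bu2SnO cat.) would give the tosylate F8. NaH in THF would then close ring B by 5-exo-tet Williamson etherification with retention at C2 to give 20.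

Further compounds
F1 | step 9 | (4R,5R)-5-[4-(allyloxy)-3-methoxyphenyl]-4-(hydroxymethyl)dihydrofuran-3(2H)-one | C=CCOc1ccc(cc1OC)[C@@H]2OCC(=O)[C@@H]2CO
F2 | step 9 | [(2R,3R)-2-[4-(allyloxy)-3-methoxyphenyl]-4-oxotetrahydrofuran-3-yl]methyl 4-(allyloxy)-3-methoxybenzoate | C=CCOc1ccc(cc1OC)[C@@H]2OCC(=O)[C@@H]2COC(=O)c2ccc(OCC=C)c(OC)c2
F3 | step 9 | (5R,6R)-2,6-bis[4-(allyloxy)-3-methoxyphenyl]-3,7-dioxabicyclo[3.3.0]oct-1-ene | C=CCOc1ccc(cc1OC)[C@@H]2OCC3=C(c4ccc(OCC=C)c(OC)c4)OC[C@H]23
F4 | step 7 | (2R,3R)-3-[4-(allyloxy)-3-methoxyphenyl]-2-({[4-(allyloxy)-3-methoxyphenyl]methoxy}methyl)-3-hydroxy-N-methoxy-N-methylpropanamide | C=CCOc1ccc(cc1OC)[C@H](O)[C@@H](COCc1ccc(OCC=C)c(OC)c1)C(=O)N(C)OC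
F5 | step 7 | (3R,4R)-4-[4-(allyloxy)-3-methoxyphenyl]-3-({[4-(allyloxy)-3-methoxyphenyl]methoxy}methyl)-1-chloro-4-hydroxybutan-2-one | C=CCOc1ccc(cc1OC)[C@H](O)[C@@H](COCc1ccc(OCC=C)c(OC)c1)C(=O)CCl
F6 | step 10 | [4-(allyloxy)-3-methoxyphenyl][(3S,4R,5R)-5-[4-(allyloxy)-3-methoxyphenyl]-3-hydroxy-4-(hydroxymethyl)tetrahydrofuran-3-yl]methanone | C=CCOc1ccc(cc1OC)[C@@H]2OC[C@](O)(C(=O)c3ccc(OCC=C)c(OC)c3)[C@@H]2CO
F7 | step 10 | (3S,4R,5R)-5-[4-(allyloxy)-3-methoxyphenyl]-3-[(S)-[4-(allyloxy)-3-methoxyphenyl](hydroxy)methyl]-4-(hydroxymethyl)tetrahydrofuran-3-ol | C=CCOc1ccc(cc1OC)[C@@H]2OC[C@](O)([C@@H](O)c3ccc(OCC=C)c(OC)c3)[C@@H]2CO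
F8 | step 10 | [(2R,3R,4S)-2-[4-(allyloxy)-3-methoxyphenyl]-4-[(S)-[4-(allyloxy)-3-methoxyphenyl](hydroxy)methyl]-4-hydroxytetrahydrofuran-3-yl]methyl 4-methylbenzenesulfonate | C=CCOc1ccc(cc1OC)[C@@H]2OC[C@](O)([C@@H](O)c3ccc(OCC=C)c(OC)c3)[C@@H]2COS(=O)(=O)c2ccc(C)cc2
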